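The route rests on disconnecting the lactone O–C8 bond of the trans-fused α-methylene-γ-butyrolactone (germacrane numbering: C12 carbonyl, C7/C8 ring fusion). The key step converts an acyclic syn-(7R,8R) γ-hydroxy tert-butyl ester, the diastereomer that chromium-catalysed 2-(alkoxycarbonyl)allylation should deliver, into the lactone in one operation: O-triflation at C8 triggers 5-exo-tet attack of the C12 ester carbonyl oxygen with inversion and loss of isobutene, setting (8S). It exploits the 1,4-disposition of C12 and C8 across C11–C7 in the five-membered ring and the trans H7/H8 relationship. The ten-membered ring is closed afterwards by ring-closing metathesis at C1=C10, whose in-ring cis geometry suits that reaction.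

Key step: step 9

Numbering: germacrane numbering is used throughout: ring alkenes C1=C10 and C4=C5, ring-fusion carbons C7 and C8, methylene-lactone carbons C11–C13 (C12 = carbonyl), C14 = acetoxymethyl carbon on C10, C15 = acyloxymethyl carbon on C4.
Assumption: the sense of induction of the chromium/bis(oxazoline) catalyst in step 8 is assigned by analogy with simple 2-(alkoxycarbonyl)allylations; should it prove opposite, the enantiomeric ligand is used.

Step 1
Reactants: 1 ethyl 2-(hydroxymethyl)prop-2-enoate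
Product: 2 ethyl 2-{[(tert-butyldimethylsilyl)oxy]methyl}prop-2-enoate
Conditions: TBSCl, imidazole, CH2Cl2, 0 °C → rt
Reagents that add atoms: tert-butyldimethylsilyl chloride, CC(C)(C)[Si](C)(C)Cl
Why: Routine silylation of the primary alcohol gives the side-chain hydroxyl a protecting group that should survive steps 2–10 and fall to fluoride in step 11.

Step 2
Reactants: 2 ethyl 2-{[(tert-butyldimethylsilyl)oxy]methyl}prop-2-enoate
Product: 3 2-{[(tert-butyldimethylsilyl)oxy]methyl}prop-2-enoic acid
Conditions: LiOH, THF/H2O, 0 °C → rt; 1 M HCl to pH 3, 0 °C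
Reagents that add atoms: lithium hydroxide, [Li+].[OH-]
Why: Saponification of the unhindered ethyl ester should proceed without touching the primary silyl ether.

Step 3
Reactants: 4 prop-2-yn-1-ol; 5 5-bromo-2-methylpent-2-ene; 6 3-bromoprop-1-ene
Product: 9 (2Z)-2-(4-methylpent-3-en-1-yl)hexa-2,5-dien-1-ol, via Grignard reagent 7 (not isolated), via alkenylmagnesium chelate 8 (not isolated)
Conditions: 5, Mg, THF, rt; then 4 (0.4 equiv), CuI (10 mol%), THF/Et2O, −10 °C → rt; then 6 (excess), 0 °C → rt; aq. NH4Cl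
Reagents that add atoms: none
Why: Copper-catalysed anti-carbomagnesiation of the propargylic alkoxide puts the alkyl group (C3–C1) on the internal carbon (C4) and magnesium on the terminal carbon (C5) cis to the CH2O group in a five-membered chelate, so copper-assisted allylation of 8 with retention should fix C15 cis to C6, which is the in-ring trans C4=C5 geometry of the target.

Step 4
Reactants: 9 (2Z)-2-(4-methylpent-3-en-1-yl)hexa-2,5-dien-1-ol; 3 2-{[(tert-butyldimethylsilyl)oxy]methyl}prop-2-enoic acid
Product: 10 (2Z)-2-(4-methylpent-3-en-1-yl)hexa-2,5-dien-1-yl 2-{[(tert-butyldimethylsilyl)oxy]methyl}prop-2-enoate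
Conditions: EDC·HCl, DMAP (cat.), CH2Cl2, 0 °C → rt
Reagents that add atoms: none
Why: Steglich-type carbodiimide esterification of the primary allylic alcohol installs the complete C15 side chain early, before any allylic halide or aldehyde is present.

Step 5
Reactants: 10 (2Z)-2-(4-methylpent-3-en-1-yl)hexa-2,5-dien-1-yl 2-{[(tert-butyldimethylsilyl)oxy]methyl}prop-2-enoate; 11 tert-butyl 2-(bromomethyl)prop-2-enoate
Product: 12 tert-butyl (2Z,5Z)-2-(bromomethyl)-6-{[(2-{[(tert-butyldimethylsilyl)oxy]methyl}prop-2-enoyl)oxy]methyl}-10-methylundeca-2,5,9-trienoate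
Conditions: 11 (5 equiv), second-generation Hoveyda–Grubbs catalyst RuCl2(H2IMes)(=CH-C6H4-2-OiPr) (5 mol%), 1,4-benzoquinone (10 mol%), CH2Cl2, 40 °C
Reagents that add atoms: none
Why: Olefin cross-metathesis joins the only monosubstituted alkene of 10 (C7) with the 1,1-disubstituted acrylate, the trisubstituted alkenes and the side-chain acrylate being spectators and the trans C4=C5 bond ruling out ring closure, and the more stable enoate geometry (ester trans to the chain, CH2Br cis to C6) should result.

Step 6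
Reactants: 13 2-[(trimethylsilyl)methyl]prop-2-en-1-yl acetate; 14 formaldehyde (used as paraformaldehyde)
Product: 15 4-hydroxy-2-methylidenebutyl acetate
Conditions: (CH2O)n, BF3·OEt2, CH2Cl2, −78 → −20 °C; aq. NaHCO3
Reagents that add atoms: none
Why: Hosomi–Sakurai reaction, in which the allylsilane attacks BF3-activated formaldehyde at its terminal carbon with allylic transposition and loss of silicon, should deliver the C8–C9–C10(=CH2)–C14 unit with the acetate already in place.

Step 7
Reactants: 15 4-hydroxy-2-methylidenebutyl acetate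
Product: 16 2-methylidene-4-oxobutyl acetate
Conditions: Dess–Martin periodinane, NaHCO3, CH2Cl2, 0 °C; used at once
Reagents that add atoms: none
Why: Buffered Dess–Martin oxidation is neutral and fast at 0 °C, which should keep the alkene of this isomerisation-prone aldehyde in the β,γ-position.

Step 8
Reactants: 12 tert-butyl (2Z,5Z)-2-(bromomethyl)-6-{[(2-{[(tert-butyldimethylsilyl)oxy]methyl}prop-2-enoyl)oxy]methyl}-10-methylundeca-2,5,9-trienoate; 16 2-methylidene-4-oxobutyl acetate
Product: 18 tert-butyl (3R,4R)-6-(acetoxymethyl)-4-hydroxy-2-methylidene-3-[(2Z)-3-{[(2-{[(tert-butyldimethylsilyl)oxy]methyl}prop-2-enoyl)oxy]methyl}-7-methylocta-2,6-dien-1-yl]hept-6-enoate, via trimethylsilyl ether 17 (not isolated)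
Conditions: CrCl2 (10 mol%), (S,S)-1,8-bis(4-isopropyl-4,5-dihydrooxazol-2-yl)-3,6-diphenyl-9H-carbazole (12 mol%), iPr2NEt (30 mol%), Mn powder, Me3SiCl, THF, 0 °C → rt, slow addition of 16; then citric acid, MeOH, 0 °C
Reagents that add atoms: none
Why: In this catalytic asymmetric Nozaki–Hiyama–Kishi 2-(alkoxycarbonyl)allylation, divalent chromium turns 12 into an allylchromium species (trivalent chromium) that adds to the aldehyde through C7 in a closed six-membered transition state, the enoate geometry keeping the C6 chain cis to the CH2Cr carbon so that the syn adduct should form, the chiral ligand selecting (7R,8R) and the tert-butyl ester blocking acyl-oxygen lactonisation.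

Step 9
Reactants: 18 tert-butyl (3R,4R)-6-(acetoxymethyl)-4-hydroxy-2-methylidene-3-[(2Z)-3-{[(2-{[(tert-butyldimethylsilyl)oxy]methyl}prop-2-enoyl)oxy]methyl}-7-methylocta-2,6-dien-1-yl]hept-6-enoate
Product: 21 (4R,5S)-5-[2-(acetoxymethyl)prop-2-en-1-yl]-3-methylidene-4-[(2Z)-3-{[(2-{[(tert-butyldimethylsilyl)oxy]methyl}prop-2-enoyl)oxy]methyl}-7-methylocta-2,6-dien-1-yl]oxolan-2-one, via C8 triflate 19 (not isolated), via lactonium triflate 20 (not isolated)
Conditions: Tf2O (1.3 equiv), 2,6-di-tert-butyl-4-methylpyridine (3 equiv), CH2Cl2, −78 → 0 °C; aq. NaHCO3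
Reagents that add atoms: none
Why: Triflation of the C8 hydroxyl gives the secondary triflate 19, whose backside is reached by the carbonyl oxygen of the γ-disposed tert-butyl ester (C12=O) in an SN2 closure to the 2-tert-butoxy lactonium ion 20, which collapses to the lactone by loss of isobutene, so the oxygen that becomes the ring oxygen bonds to C8 in the ring-closing event. The closest known reaction type is anchimerically assisted dealkylative lactonisation, as in the halolactonisation of tert-butyl esters and the invertive closure of N-Boc amino alcohol sulfonates to oxazolidinones. The only ring closed is the five-membered lactone, by 5-exo-tet attack on sp3 carbon. The configuration at C8 is set by stereospecific inversion of the (8R)-triflate while C7 is untouched, so the syn (7R,8R) adduct of step 8 should become the trans-fused (7R,8S) lactone. The step needs O-alkylation to outrun elimination toward C7 or C9, homoallyl participation of the C10 alkene and any retentive acyl-oxygen lactonisation; this is secured by the five-membered geometry of the neighbouring group, the low temperature with a hindered non-nucleophilic base, the acyclic substrate (no transannular alkene near C8) and the tert-butyl ester, which resists attack at its carbonyl by the alcohol but ionises readily once O-alkylated.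

Step 10
Reactants: 21 (4R,5S)-5-[2-(acetoxymethyl)prop-2-en-1-yl]-3-methylidene-4-[(2Z)-3-{[(2-{[(tert-butyldimethylsilyl)oxy]methyl}prop-2-enoyl)oxy]methyl}-7-methylocta-2,6-dien-1-yl]oxolan-2-one
Product: 22 (7R,8S)-14-acetoxy-15-[(2-{[(tert-butyldimethylsilyl)oxy]methyl}prop-2-enoyl)oxy]germacra-1(10),4,11(13)-trien-12,8-olide (C9 cis to C2 across C1=C10; C15 cis to C6 across C4=C5)
Conditions: second-generation Grubbs catalyst RuCl2(H2IMes)(PCy3)(=CHPh) (15 mol%, in portions), 1,4-benzoquinone (20 mol%), toluene (1 mM), 70 °C, Ar sparge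
Reagents that add atoms: none
Why: Ring-closing metathesis should load ruthenium at C1 with loss of isobutene and close onto the 1,1-disubstituted C10 alkene, because the trans C4=C5 bond forbids the eight-membered ring through the lactone methylene, the hindered electron-poor side-chain acrylate is a poor partner, and a ten-membered ring favours the new trisubstituted alkene in the required in-ring cis geometry.

Step 11
Reactants: 22 (7R,8S)-14-acetoxy-15-[(2-{[(tert-butyldimethylsilyl)oxy]methyl}prop-2-enoyl)oxy]germacra-1(10),4,11(13)-trien-12,8-olide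
Product: 23 (7R,8S)-14-acetoxy-15-{[2-(hydroxymethyl)prop-2-enoyl]oxy}germacra-1(10),4,11(13)-trien-12,8-olide (CNP0126545.1)
Conditions: HF·pyridine, pyridine, THF, 0 °C → rt
Reagents that add atoms: none
Why: Buffered fluoride cleavage of the primary silyl ether should spare the allylic acetate, the acrylate ester and the α-methylene lactone and leaves both stereocentres untouched.

Compound list
1 | ethyl 2-(hydroxymethyl)prop-2-enoate | C=C(CO)C(=O)OCC | starting material
2 | ethyl 2-{[(tert-butyldimethylsilyl)oxy]methyl}prop-2-enoate | C=C(CO[Si](C)(C)C(C)(C)C)C(=O)OCC | intermediate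
3 | 2-{[(tert-butyldimethylsilyl)oxy]methyl}prop-2-enoic acid | C=C(CO[Si](C)(C)C(C)(C)C)C(=O)O | intermediate
4 | prop-2-yn-1-ol | C#CCO | starting material
5 | 5-bromo-2-methylpent-2-ene | CC(C)=CCCBr | starting material
6 | 3-bromoprop-1-ene (allyl bromide) | C=CCBr | starting material
7 | (4-methylpent-3-en-1-yl)magnesium bromide | CC(C)=CCC[Mg]Br | intermediate
8 | 4-(4-methylpent-3-en-1-yl)-2,5-dihydro-1,2-oxamagnesole (cyclic alkenylmagnesium alkoxide, Mg on C5 cis to CH2O) | CC(C)=CCCC1=C[Mg]OC1 | intermediate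
9 | (2Z)-2-(4-methylpent-3-en-1-yl)hexa-2,5-dien-1-ol | OC/C(CCC=C(C)C)=C\CC=C | intermediate
10 | (2Z)-2-(4-methylpent-3-en-1-yl)hexa-2,5-dien-1-yl 2-{[(tert-butyldimethylsilyl)oxy]methyl}prop-2-enoate | C=C(CO[Si](C)(C)C(C)(C)C)C(=O)OC/C(CCC=C(C)C)=C\CC=C | intermediate
11 | tert-butyl 2-(bromomethyl)prop-2-enoate | C=C(CBr)C(=O)OC(C)(C)C | starting material
12 | tert-butyl (2Z,5Z)-2-(bromomethyl)-6-{[(2-{[(tert-butyldimethylsilyl)oxy]methyl}prop-2-enoyl)oxy]methyl}-10-methylundeca-2,5,9-trienoate | BrC/C(C(=O)OC(C)(C)C)=C\C/C=C(\COC(=O)C(=C)CO[Si](C)(C)C(C)(C)C)CCC=C(C)C | intermediate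
13 | 2-[(trimethylsilyl)methyl]prop-2-en-1-yl acetate | CC(=O)OCC(=C)C[Si](C)(C)C | starting material
14 | formaldehyde (used as paraformaldehyde) | C=O | starting material
15 | 4-hydroxy-2-methylidenebutyl acetate | CC(=O)OCC(=C)CCO | intermediate
16 | 2-methylidene-4-oxobutyl acetate | CC(=O)OCC(=C)CC=O | intermediate
17 | 4-O-trimethylsilyl ether of 18 (3R,4R) | CC(C)(C)OC(=O)C(=C)[C@@H](C/C=C(\COC(=O)C(=C)CO[Si](C)(C)C(C)(C)C)CCC=C(C)C)[C@H](O[Si](C)(C)C)CC(=C)COC(C)=O | intermediate
18 | tert-butyl (3R,4R)-6-(acetoxymethyl)-4-hydroxy-2-methylidene-3-[(2Z)-3-{[(2-{[(tert-butyldimethylsilyl)oxy]methyl}prop-2-enoyl)oxy]methyl}-7-methylocta-2,6-dien-1-yl]hept-6-enoate (syn; 7R,8R in germacrane numbering) | CC(C)(C)OC(=O)C(=C)[C@@H](C/C=C(\COC(=O)C(=C)CO[Si](C)(C)C(C)(C)C)CCC=C(C)C)[C@H](O)CC(=C)COC(C)=O | intermediate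
19 | 4-O-trifluoromethanesulfonate of 18 (3R,4R) | CC(C)(C)OC(=O)C(=C)[C@@H](C/C=C(\COC(=O)C(=C)CO[Si](C)(C)C(C)(C)C)CCC=C(C)C)[C@H](OS(=O)(=O)C(F)(F)F)CC(=C)COC(C)=O | intermediate
20 | (2S,3R)-2-[2-(acetoxymethyl)prop-2-en-1-yl]-5-tert-butoxy-4-methylidene-3-[(2Z)-3-(acyloxymethyl)-7-methylocta-2,6-dien-1-yl]-3,4-dihydro-2H-furan-1-ium trifluoromethanesulfonate (acyl = 2-{[(tert-butyldimethylsilyl)oxy]methyl}prop-2-enoyl) | C=C1C(OC(C)(C)C)=[O+][C@@H](CC(=C)COC(C)=O)[C@@H]1C/C=C(\COC(=O)C(=C)CO[Si](C)(C)C(C)(C)C)CCC=C(C)C.[O-]S(=O)(=O)C(F)(F)F | intermediate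
21 | (4R,5S)-5-[2-(acetoxymethyl)prop-2-en-1-yl]-3-methylidene-4-[(2Z)-3-{[(2-{[(tert-butyldimethylsilyl)oxy]methyl}prop-2-enoyl)oxy]methyl}-7-methylocta-2,6-dien-1-yl]oxolan-2-one (trans-lactone; 7R,8S) | C=C1C(=O)O[C@@H](CC(=C)COC(C)=O)[C@@H]1C/C=C(\COC(=O)C(=C)CO[Si](C)(C)C(C)(C)C)CCC=C(C)C | intermediate
22 | (7R,8S)-14-acetoxy-15-[(2-{[(tert-butyldimethylsilyl)oxy]methyl}prop-2-enoyl)oxy]germacra-1(10),4,11(13)-trien-12,8-olide (in-ring cis C1=C10, in-ring trans C4=C5) | C=C(CO[Si](C)(C)C(C)(C)C)C(=O)OC/C1=C\C[C@@H]2C(=C)C(=O)O[C@H]2C/C(COC(C)=O)=C\CC1 | intermediate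
23 | (7R,8S)-14-acetoxy-15-{[2-(hydroxymethyl)prop-2-enoyl]oxy}germacra-1(10),4,11(13)-trien-12,8-olide (trans-fused lactone; in-ring cis C1=C10, in-ring trans C4=C5) | C=C(CO)C(=O)OC/C1=C\C[C@@H]2C(=C)C(=O)O[C@H]2C/C(COC(C)=O)=C\CC1 | target

Total step count: 11. Longest linear sequence: 8 steps (steps 1, 2, 4, 5, 8, 9, 10, 11).

Steps most likely to fail

Step 10 (ring-closing metathesis). What may go wrong: intermolecular metathesis (oligomerisation) outrunning closure of the strained ten-membered ring on the rigid trans-lactone, slow loading of ruthenium at the isopropylidene terminus, or closure to the in-ring trans alkene. Fallback, from 18 back to 22: the order of the two ring closures is reversed and the lactone is made by a Mitsunobu reaction instead of ester participation. The conformationally free diene 18 is cyclised under the conditions of step 10 to the macrocyclic (7R,8R)-hydroxy tert-butyl ester F1. Me3SiOTf/2,6-lutidine (CH2Cl2, 0 °C, then pH 5 buffer) converts the tert-butyl ester into the macrocyclic hydroxy acid F2. PPh3/DIAD (toluene, 0 °C) then closes the O–C8 bond with inversion and should give 22.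

Step 8 (asymmetric allylation). What may go wrong: base- or Lewis-acid-induced migration of the alkene of 16 into conjugation before addition, silyl dienol ether formation, or erosion of syn- and enantioselectivity when catalyst turnover is slow. Fallback, from 10 and 11 back to 18: a boron-based allylation through a closed chair transition state at low temperature, free of amine and chlorosilane. 11 is borylated (B2pin2, CuCl, KOAc, DMF, rt) to tert-butyl 2-[(4,4,5,5-tetramethyl-1,3,2-dioxaborolan-2-yl)methyl]prop-2-enoate F3. Cross-metathesis of F3 with 10 under the conditions of step 5 gives the allylboronate F4, with CH2B cis to C6. Addition of F4 to 16, catalysed by the chiral phosphoric acid 3,3′-bis(2,4,6-triisopropylphenyl)-1,1′-binaphthalene-2,2′-diyl hydrogen phosphate (toluene, −30 °C, aqueous work-up), should give the syn adduct 18, the catalyst enantiomer being chosen for (7R,8R).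

Step 5 (cross-metathesis). What may go wrong: the hindered, electron-poor acrylate fails to cross-couple, so that homodimerisation of 10, migration of the skipped diene into conjugation or loss of the allylic bromide dominates. Fallback, from the chelate 8 back to 12: the C6–C7 unit is added by cross-coupling and the bromomethyl acrylate is built from an aldehyde. 8 is quenched with I2 to give (2Z)-3-iodo-2-(4-methylpent-3-en-1-yl)prop-2-en-1-ol F5. Esterification with 3 (conditions of step 4) gives the iodo ester F6. Negishi coupling with (1,3-dioxolan-2-ylmethyl)zinc bromide (Pd(PPh3)4, zerovalent palladium, THF, rt) gives the dioxolane F7. Et3SiOTf/2,4,6-collidine followed by water frees the β,γ-unsaturated aldehyde F8. Addition of the α-alanyl acrylate made from tert-butyl propiolate, iBu2AlH and N-methylmorpholine N-oxide (THF, 0 °C) gives the Morita–Baylis–Hillman-type alcohol F9. N-Bromosuccinimide/Me2S (CH2Cl2, 0 °C) converts F9 with allylic transposition into 12.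

Further compounds
F1 | step 10 | tert-butyl (7R,8R)-14-acetoxy-15-[(2-{[(tert-butyldimethylsilyl)oxy]methyl}prop-2-enoyl)oxy]-8-hydroxygermacra-1(10),4,11(13)-trien-12-oate (ring alkene geometries as in 22) | C=C(CO[Si](C)(C)C(C)(C)C)C(=O)OC/C1=C\C[C@H](C(=C)C(=O)OC(C)(C)C)[C@H](O)C/C(COC(C)=O)=C\CC1
F2 | step 10 | (7R,8R)-14-acetoxy-15-[(2-{[(tert-butyldimethylsilyl)oxy]methyl}prop-2-enoyl)oxy]-8-hydroxygermacra-1(10),4,11(13)-trien-12-oic acid | C=C(CO[Si](C)(C)C(C)(C)C)C(=O)OC/C1=C\C[C@H](C(=C)C(=O)O)[C@H](O)C/C(COC(C)=O)=C\CC1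
F3 | step 8 | tert-butyl 2-[(4,4,5,5-tetramethyl-1,3,2-dioxaborolan-2-yl)methyl]prop-2-enoate | C=C(CB1OC(C)(C)C(C)(C)O1)C(=O)OC(C)(C)C
F4 | step 8 | tert-butyl (2E,5Z)-6-{[(2-{[(tert-butyldimethylsilyl)oxy]methyl}prop-2-enoyl)oxy]methyl}-10-methyl-2-[(4,4,5,5-tetramethyl-1,3,2-dioxaborolan-2-yl)methyl]undeca-2,5,9-trienoate | CC1(C)OB(C/C(C(=O)OC(C)(C)C)=C\C/C=C(\COC(=O)C(=C)CO[Si](C)(C)C(C)(C)C)CCC=C(C)C)OC1(C)C
F5 | step 5 | (2Z)-3-iodo-2-(4-methylpent-3-en-1-yl)prop-2-en-1-ol | OC/C(CCC=C(C)C)=C\I
F6 | step 5 | (2Z)-3-iodo-2-(4-methylpent-3-en-1-yl)prop-2-en-1-yl 2-{[(tert-butyldimethylsilyl)oxy]methyl}prop-2-enoate | C=C(CO[Si](C)(C)C(C)(C)C)C(=O)OC/C(CCC=C(C)C)=C\I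
F7 | step 5 | (2Z)-4-(1,3-dioxolan-2-yl)-2-(4-methylpent-3-en-1-yl)but-2-en-1-yl 2-{[(tert-butyldimethylsilyl)oxy]methyl}prop-2-enoate | C=C(CO[Si](C)(C)C(C)(C)C)C(=O)OC/C(CCC=C(C)C)=C\CC1OCCO1
F8 | step 5 | (2Z)-2-(4-methylpent-3-en-1-yl)-5-oxopent-2-en-1-yl 2-{[(tert-butyldimethylsilyl)oxy]methyl}prop-2-enoate | C=C(CO[Si](C)(C)C(C)(C)C)C(=O)OC/C(CCC=C(C)C)=C\CC=O
F9 | step 5 | tert-butyl (5Z)-6-{[(2-{[(tert-butyldimethylsilyl)oxy]methyl}prop-2-enoyl)oxy]methyl}-3-hydroxy-10-methyl-2-methylideneundeca-5,9-dienoate (racemic at C3) | C=C(C(=O)OC(C)(C)C)C(O)C/C=C(\COC(=O)C(=C)CO[Si](C)(C)C(C)(C)C)CCC=C(C)C
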